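**Strategy.** Both halves of the target are the same 2,3-cis flavan-3-ol, so the dimer is cut at C4(upper)–C6(lower) into benzylated monomer 11, used as nucleophile and, after C4 oxidation, as electrophile. Ring C of 11, hence of both units, is not made as a pyran. An enantioselective carbene C–H insertion gives a cis-2-aryl-2,3-dihydrobenzofuran-3-ylmethanol; in the key step the ring A carbon C4a, activated by O7 (para) and O1 (on the ortho carbon), migrates from C3 to the exocyclic CH2 through a phenonium ion while water enters at C3 from the opposite side. One operation inserts C4 into the furan ring, giving the chroman, and sets the C3 hydroxyl cis to the C2 aryl group.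

Key step: step 6

Assumption: Rh2(S-PTTL)4 is taken to deliver the (2R,3S) enantiomer of ester 7; should the sense of induction be the opposite, the mirror-image catalyst Rh2(R-PTTL)4 is used and nothing else changes.

Remark: the C2 descriptor changes from R (7–9) to S (11) only because the CIP priorities change; this atom is never touched.

**Step 1**
Reactants: 1 3-(benzyloxy)phenol
Product: 2 5-(benzyloxy)-2-iodophenol
Conditions: I2, NaHCO3, THF/H2O, 0 °C to rt
Reagents that add atoms: iodine, II
Why: Electrophilic aromatic iodination of the phenol at the unhindered position ortho to OH and para to OBn, which both oxygens activate; the regioisomeric iodide should be removed by chromatography.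

**Step 2**
Reactants: 2 5-(benzyloxy)-2-iodophenol; 3 3,4-bis(benzyloxy)benzyl chloride
Product: 4 4-(benzyloxy)-2-{[3,4-bis(benzyloxy)phenyl]methoxy}-1-iodobenzene
Conditions: K2CO3, NaI (cat.), DMF, 50 °C
Reagents that add atoms: none
Why: Williamson ether synthesis of the phenoxide with a reactive benzylic chloride; the CH2 introduced here becomes C2 of the flavan.

**Step 3**
Reactants: 4 4-(benzyloxy)-2-{[3,4-bis(benzyloxy)phenyl]methoxy}-1-iodobenzene; 5 ethyl diazoacetate
Product: 6 ethyl [4-(benzyloxy)-2-{[3,4-bis(benzyloxy)phenyl]methoxy}phenyl](diazo)acetate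
Conditions: Pd(PPh3)4 (5 mol%), Ag2CO3 (0.5 equiv), Et3N, toluene, rt
Reagents that add atoms: none
Why: Palladium-catalysed cross-coupling of an aryl iodide with the C–H bond of an acceptor diazo ester (oxidative addition to zerovalent palladium, silver-assisted palladation of the diazo carbon, reductive elimination), which keeps the diazo group and gives the aryldiazoacetate directly.

**Step 4**
Reactants: 6 ethyl [4-(benzyloxy)-2-{[3,4-bis(benzyloxy)phenyl]methoxy}phenyl](diazo)acetate
Product: 7 ethyl (2R,3S)-6-(benzyloxy)-2-[3,4-bis(benzyloxy)phenyl]-2,3-dihydro-1-benzofuran-3-carboxylate (2,3-cis)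
Conditions: Rh2(S-PTTL)4 (dirhodium tetrakis[N-phthaloyl-(S)-tert-leucinate], 1 mol%), toluene, −60 °C
Reagents that add atoms: none
Why: Intramolecular 1,5 C–H insertion of the dirhodium donor/acceptor carbenoid into the benzylic ether C–H bond closes the dihydrofuran ring; the insertion is kinetically cis-selective and the chiral carboxylate ligands set both new stereocentres (C2 R, C3 S).

**Step 5**
Reactants: 7 ethyl (2R,3S)-6-(benzyloxy)-2-[3,4-bis(benzyloxy)phenyl]-2,3-dihydro-1-benzofuran-3-carboxylate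
Product: 8 [(2R,3R)-6-(benzyloxy)-2-[3,4-bis(benzyloxy)phenyl]-2,3-dihydro-1-benzofuran-3-yl]methanol (2,3-cis)
Conditions: LiAlH4, THF, −20 °C
Reagents that add atoms: none
Why: Hydride reduction of the ester to the primary alcohol at low temperature, so that the base-labile cis C3 centre is not epimerised (the change of the C3 descriptor from S to R is only a change of CIP priorities).

**Step 6**
Reactants: 8 [(2R,3R)-6-(benzyloxy)-2-[3,4-bis(benzyloxy)phenyl]-2,3-dihydro-1-benzofuran-3-yl]methanol
Product: 11 (2S,3S)-7-(benzyloxy)-2-[3,4-bis(benzyloxy)phenyl]-3,4-dihydro-2H-chromen-3-ol, via mesylate 9 (not isolated), via phenonium ion 10 (not isolated)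
Conditions: MsCl, Et3N, CH2Cl2, 0 °C; aqueous wash, then crude 9 in (CF3)2CHOH/H2O (4:1), 2,6-lutidine, 40 °C
Reagents that add atoms: water, O (supplies the 3-hydroxyl oxygen of 11); methanesulfonyl chloride, CS(=O)(=O)Cl (its atoms stay only in intermediates 9 and 10)
Why: Mesylate 9 ionises with anchimeric assistance: the ring A carbon C3a of the benzofuran (the later C4a, para to the benzyloxy oxygen and ortho to the carbon bearing O1) attacks the CH2 carbon from the rear (Ar1-3 participation, a 3-exo-tet closure to the spirocyclopropane of phenonium ion 10), and water then opens the three-membered ring at C3 anti to the old C3–aryl bond, so that this bond is exchanged for the new C4–C4a bond (Wagner–Meerwein 1,2-aryl shift). The closest known reaction type is the solvolytic ring expansion of indan-1-ylmethyl and related benzo-fused cycloalkylmethyl sulfonates to the next larger benzo-fused 2-ol through phenonium ions. Ring C is therefore not closed onto oxygen but arises from the five-membered ring O1–C2–C3–C4a–C8a by insertion of the former CH2 as C4. C2 is not touched and keeps its configuration; the new C3 stereocentre is set by the invertive opening, so the cis relation of aryl and CH2OMs in 9 becomes the 2,3-cis relation of aryl and OH in 11. The step needs opening at C3 and not at CH2: this should be favoured by the higher substitution of C3 and by relief of the cis strain of the five-membered ring, and the 2,3-cis product should not re-ionise because its axial C3–O bond is not antiperiplanar to C4–C4a. Attack at CH2 only returns alcohol 8, which is mesylated again.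

**Step 7**
Reactants: 11 (2S,3S)-7-(benzyloxy)-2-[3,4-bis(benzyloxy)phenyl]-3,4-dihydro-2H-chromen-3-ol
Product: 12 (2S,3S,4R)-7-(benzyloxy)-2-[3,4-bis(benzyloxy)phenyl]-4-(2-ethoxyethoxy)-3,4-dihydro-2H-chromen-3-ol (2,3-cis-3,4-trans)
Conditions: DDQ, 2-ethoxyethanol, CH2Cl2, rt
Reagents that add atoms: 2-ethoxyethanol, CCOCCO
Why: Oxidative benzylic C–H functionalisation: DDQ abstracts hydride from C4, which is ortho/para-activated by O1 and O7 of ring A, and the alcohol adds to the cation anti to the axial 3-hydroxyl; the C4 configuration is of no consequence because the centre is ionised again in step 8.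

**Step 8**
Reactants: 12 (2S,3S,4R)-7-(benzyloxy)-2-[3,4-bis(benzyloxy)phenyl]-4-(2-ethoxyethoxy)-3,4-dihydro-2H-chromen-3-ol; 11 (2S,3S)-7-(benzyloxy)-2-[3,4-bis(benzyloxy)phenyl]-3,4-dihydro-2H-chromen-3-ol (4 equiv, excess recovered)
Product: 13 hexa-O-benzyl ether of 14 (2,3-cis-3,4-trans upper unit linked from C4 to C6 of the 2,3-cis lower unit; all five stereocentres as in 14)
Conditions: TMSOTf (cat.), CH2Cl2, −78 °C
Reagents that add atoms: none
Why: TMSOTf ionises the C4 benzylic ether to the flavan-4-yl cation, which C6 of 11 (para to O1, ortho to O7, less hindered than C8) attacks in a Friedel–Crafts alkylation from the face opposite the axial 3-hydroxyl, setting C4 with the 3,4-trans relation; the excess of 11 should suppress capture by 12 or 13.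

**Step 9**
Reactants: 13 hexa-O-benzyl ether of 14
Product: 14 (2S,3S,4R)-2-(3,4-dihydroxyphenyl)-4-[(2S,3S)-2-(3,4-dihydroxyphenyl)-3,7-dihydroxy-3,4-dihydro-2H-chromen-6-yl]-3,4-dihydro-2H-chromene-3,7-diol
Conditions: H2 (1 atm), Pd(OH)2/C, THF/MeOH/H2O, rt
Reagents that add atoms: none
Why: Hydrogenolysis of the six benzyl ethers under neutral conditions should leave the interflavan bond and all five stereocentres untouched.

**Compound list**
1 | 3-(benzyloxy)phenol | Oc1cccc(OCc2ccccc2)c1 | starting material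
2 | 5-(benzyloxy)-2-iodophenol | Oc1cc(OCc2ccccc2)ccc1I | intermediate
3 | 3,4-bis(benzyloxy)benzyl chloride | ClCc1ccc(OCc2ccccc2)c(OCc2ccccc2)c1 | starting material
4 | 4-(benzyloxy)-2-{[3,4-bis(benzyloxy)phenyl]methoxy}-1-iodobenzene | Ic1ccc(OCc2ccccc2)cc1OCc1ccc(OCc2ccccc2)c(OCc2ccccc2)c1 | intermediate
5 | ethyl diazoacetate | CCOC(=O)C=[N+]=[N-] | starting material
6 | ethyl [4-(benzyloxy)-2-{[3,4-bis(benzyloxy)phenyl]methoxy}phenyl](diazo)acetate | CCOC(=O)C(=[N+]=[N-])c1ccc(OCc2ccccc2)cc1OCc1ccc(OCc2ccccc2)c(OCc2ccccc2)c1 | intermediate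
7 | ethyl (2R,3S)-6-(benzyloxy)-2-[3,4-bis(benzyloxy)phenyl]-2,3-dihydro-1-benzofuran-3-carboxylate (cis) | c1cc2c(cc1OCc1ccccc1)O[C@@H](c1ccc(OCc3ccccc3)c(OCc3ccccc3)c1)[C@H]2C(=O)OCC | intermediate
8 | [(2R,3R)-6-(benzyloxy)-2-[3,4-bis(benzyloxy)phenyl]-2,3-dihydro-1-benzofuran-3-yl]methanol (cis) | c1cc2c(cc1OCc1ccccc1)O[C@@H](c1ccc(OCc3ccccc3)c(OCc3ccccc3)c1)[C@H]2CO | intermediate
9 | [(2R,3R)-6-(benzyloxy)-2-[3,4-bis(benzyloxy)phenyl]-2,3-dihydro-1-benzofuran-3-yl]methyl methanesulfonate (cis) | c1cc2c(cc1OCc1ccccc1)O[C@@H](c1ccc(OCc3ccccc3)c(OCc3ccccc3)c1)[C@H]2COS(C)(=O)=O | intermediate (not isolated)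
10 | phenonium ion of 9: spirocyclopropane arenium ion bridging C3 and the former CH2 through the ring A ipso carbon, cyclopropane cis to the C2 aryl group, methanesulfonate counter-ion | C(c1ccccc1)[O+]=C1C=C[C@@]23C[C@@H]2[C@H](c2ccc(OCc4ccccc4)c(OCc4ccccc4)c2)OC3=C1.CS(=O)(=O)[O-] | intermediate (not isolated)
11 | (2S,3S)-7-(benzyloxy)-2-[3,4-bis(benzyloxy)phenyl]-3,4-dihydro-2H-chromen-3-ol (2,3-cis) | c1cc2c(cc1OCc1ccccc1)O[C@@H](c1ccc(OCc3ccccc3)c(OCc3ccccc3)c1)[C@@H](O)C2 | intermediate
12 | (2S,3S,4R)-7-(benzyloxy)-2-[3,4-bis(benzyloxy)phenyl]-4-(2-ethoxyethoxy)-3,4-dihydro-2H-chromen-3-ol (2,3-cis-3,4-trans) | C(c1ccccc1)Oc1ccc2c(c1)O[C@@H](c1ccc(OCc3ccccc3)c(OCc3ccccc3)c1)[C@@H](O)[C@@H]2OCCOCC | intermediate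
13 | hexa-O-benzyl ether of 14 (all five stereocentres as in 14) | C(c1ccccc1)Oc1ccc2c(c1)O[C@@H](c1ccc(OCc3ccccc3)c(OCc3ccccc3)c1)[C@@H](O)[C@@H]2c1cc2c(cc1OCc1ccccc1)O[C@@H](c1ccc(OCc3ccccc3)c(OCc3ccccc3)c1)[C@@H](O)C2 | intermediate
14 | (2S,3S,4R)-2-(3,4-dihydroxyphenyl)-4-[(2S,3S)-2-(3,4-dihydroxyphenyl)-3,7-dihydroxy-3,4-dihydro-2H-chromen-6-yl]-3,4-dihydro-2H-chromene-3,7-diol | Oc1ccc2c(c1)O[C@@H](c1ccc(O)c(O)c1)[C@@H](O)[C@@H]2c1cc2c(cc1O)O[C@@H](c1ccc(O)c(O)c1)[C@@H](O)C2 | target

**Totals.** Total step count: 9. Longest linear sequence: 9 steps (monomer 11 enters step 8 twice, as such and as 12).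

**Steps most likely to fail**

Step 6. Water may open the phenonium ion at the CH2 carbon instead of C3, which only regenerates unrearranged material, and the ionising medium may also cleave the benzylic C2–O1 bond. The fallback sets out from ester 7 and enforces the regiochemistry by a hydroxyl at C3. Ester 7 is deprotonated with KN(SiMe3)2 in THF at −78 °C and the enolate is hydroxylated with 2-(phenylsulfonyl)-3-phenyloxaziridine to the 3-hydroxy ester F1. LiAlH4 reduces it to the diol F2, and TsCl in pyridine sulfonylates only the primary hydroxyl to give the monotosylate F3. LiClO4 and CaCO3 in THF at 50 °C then trigger a semipinacol rearrangement in which the same ring A carbon migrates to the CH2 carbon while the C3 hydroxyl becomes the carbonyl group, giving the ring-expanded (2S)-chroman-3-one F4. LiBH(s-Bu)3 in THF at −78 °C attacks equatorially and should give the axial, 2,3-cis alcohol; the route is rejoined at 11.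

Step 7. Hydride abstraction may occur at C2 (benzylic to ring B and next to O1) instead of C4, or may stall because ring A lacks a 5-oxygen. The fallback sets out from 11 and uses acetoxylation by Pb(OAc)4 with a participating 3-acyl group. Ac2O in pyridine gives the 3-acetate F5, and Pb(OAc)4 in benzene at 60 °C acetoxylates the benzylic C4 to the 3,4-diacetate F6. BF3·OEt2 in CH2Cl2 ionises the 4-acetoxy group of F6 in the presence of excess 11; the neighbouring 3-acetoxy group shields its own face, so the arene should enter trans and give the mono-acetylated dimer F7. K2CO3 in MeOH/THF removes the acetate, and the route is rejoined at 13.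

Step 8. The cation may be captured by ring A of a second molecule of 12 or of product 13, leading to oligomers. The fallback sets out from 12 and blocks its own nucleophilic position. NBS in CH2Cl2 at −20 °C brominates C6 of ring A (para to O1, ortho to O7) to give the 6-bromo electrophile F8. TMSOTf-mediated coupling of F8 with 11 (1.5 equiv) gives the bromo dimer F9. Hydrogenolysis under the conditions of step 9 with Et3N added removes the bromine together with the benzyl groups, and the route is rejoined at 14.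

**Further compounds**
F1 | step 6 | ethyl (2S,3R)-6-(benzyloxy)-2-[3,4-bis(benzyloxy)phenyl]-3-hydroxy-2,3-dihydro-1-benzofuran-3-carboxylate (hydroxyl expected trans to the aryl group; C3 is lost later) | c1cc2c(cc1OCc1ccccc1)O[C@@H](c1ccc(OCc3ccccc3)c(OCc3ccccc3)c1)[C@@]2(O)C(=O)OCC
F2 | step 6 | (2S,3S)-6-(benzyloxy)-2-[3,4-bis(benzyloxy)phenyl]-3-(hydroxymethyl)-2,3-dihydro-1-benzofuran-3-ol | c1cc2c(cc1OCc1ccccc1)O[C@@H](c1ccc(OCc3ccccc3)c(OCc3ccccc3)c1)[C@@]2(O)CO
F3 | step 6 | [(2S,3S)-6-(benzyloxy)-2-[3,4-bis(benzyloxy)phenyl]-3-hydroxy-2,3-dihydro-1-benzofuran-3-yl]methyl 4-methylbenzenesulfonate | c1cc2c(cc1OCc1ccccc1)O[C@@H](c1ccc(OCc3ccccc3)c(OCc3ccccc3)c1)[C@@]2(O)COS(=O)(=O)c1ccc(C)cc1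
F4 | step 6 | (2S)-7-(benzyloxy)-2-[3,4-bis(benzyloxy)phenyl]-2H-chromen-3(4H)-one | c1cc2c(cc1OCc1ccccc1)O[C@@H](c1ccc(OCc3ccccc3)c(OCc3ccccc3)c1)C(=O)C2
F5 | step 7 | 3-O-acetate of 11 (2,3-cis) | c1cc2c(cc1OCc1ccccc1)O[C@@H](c1ccc(OCc3ccccc3)c(OCc3ccccc3)c1)[C@@H](OC(C)=O)C2
F6 | step 7 | 4-acetoxy derivative of F5 (2,3-cis-3,4-trans diacetate; C2 and C3 as in 11) | C(c1ccccc1)Oc1ccc2c(c1)O[C@@H](c1ccc(OCc3ccccc3)c(OCc3ccccc3)c1)[C@@H](OC(C)=O)[C@@H]2OC(C)=O
F7 | step 7 | 13 carrying an acetate on the 3-hydroxyl of the upper unit | C(c1ccccc1)Oc1ccc2c(c1)O[C@@H](c1ccc(OCc3ccccc3)c(OCc3ccccc3)c1)[C@@H](OC(C)=O)[C@@H]2c1cc2c(cc1OCc1ccccc1)O[C@@H](c1ccc(OCc3ccccc3)c(OCc3ccccc3)c1)[C@@H](O)C2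
F8 | step 8 | 6-bromo derivative of 12 (configuration as in 12) | C(c1ccccc1)Oc1c(Br)cc2c(c1)O[C@@H](c1ccc(OCc3ccccc3)c(OCc3ccccc3)c1)[C@@H](O)[C@@H]2OCCOCC
F9 | step 8 | 13 carrying bromine at C6 of the upper unit | C(c1ccccc1)Oc1c(Br)cc2c(c1)O[C@@H](c1ccc(OCc3ccccc3)c(OCc3ccccc3)c1)[C@@H](O)[C@@H]2c1cc2c(cc1OCc1ccccc1)O[C@@H](c1ccc(OCc3ccccc3)c(OCc3ccccc3)c1)[C@@H](O)C2
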